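**Retrosynthetic overview**
- The target comes from its hexa-O-benzyl ether by one final hydrogenolysis. The 7-O-gallate is installed at the start on phloroglucinaldehyde. The 4-O-acylated aldehyde is mirror-symmetric, so either ortho OH can become O1 and the other ends as 5-OH.
- The C3 carbinol comes from a C3 ketone by reagent-controlled reduction (gives 2,3-trans). The ketone comes from a C3 nitro group by a Nef reaction, so C3 is carried as a masked acyl anion.
- Key disconnection C3–C4 (together with O1–C2): tandem oxa-Michael/nitro-aldol of the ring A aldehyde with the ring B nitrostyrene. The C3 nitronate attacks the formyl carbon C4.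
- The nitrostyrene comes from the ring B aldehyde and nitromethane. The nitromethane carbon acts as a carbonyl 1,1-dianion joining two aldehyde carbons.
- Rings A and B and the galloyl ring are bought. Ring C is the only ring formed, in the key step, which also sets C2.

Assumption: the acid chloride used in step 2 is bought as such, and step 3 is written for the aminocatalyst enantiomer that gives the 2S chromene (both enantiomers are equally available).

Step 1
Reactants: 1 3,4,5-tris(benzyloxy)benzaldehyde; 2 nitromethane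
Product: 3 (E)-1,2,3-tris(benzyloxy)-5-(2-nitroethenyl)benzene
Conditions: NH4OAc (0.5 equiv), AcOH, 100 °C
Reagents that add atoms: none
Why: Henry (nitro-aldol) condensation, in which the nitronate of 2 adds to the aldehyde and the benzylic nitro alcohol dehydrates in the acidic buffer to the conjugated E-nitroalkene (the thermodynamic isomer), with no stereocentre formed.

Step 2
Reactants: 4 2,4,6-trihydroxybenzaldehyde; 5 3,4,5-tris(benzyloxy)benzoyl chloride
Product: 6 4-formyl-3,5-dihydroxyphenyl 3,4,5-tris(benzyloxy)benzoate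
Conditions: i-Pr2NEt (1.0 equiv), 5 (0.95 equiv, slow addition), THF, −40 to 0 °C
Reagents that add atoms: none
Why: Chemoselective phenol O-acylation (Einhorn-type esterification), in which one equivalent of base ionises only the most acidic, non-chelated 4-OH para to the formyl group, while the two equivalent ortho OH groups share the hydrogen bond to the formyl oxygen and stay free, so no further differentiation of the later O1, 5-OH and 7-O positions is needed.

Step 3
Reactants: 6 4-formyl-3,5-dihydroxyphenyl 3,4,5-tris(benzyloxy)benzoate; 3 (E)-1,2,3-tris(benzyloxy)-5-(2-nitroethenyl)benzene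
Product: 8 (2S)-5-hydroxy-3-nitro-2-[3,4,5-tris(benzyloxy)phenyl]-2H-chromen-7-yl 3,4,5-tris(benzyloxy)benzoate, via nitrochromanol 7 (not isolated)
Conditions: 2-[diphenyl(triethylsilyloxy)methyl]pyrrolidine (20 mol%, enantiomer giving the 2S chromene), 2-nitrobenzoic acid (20 mol%), toluene, 4 Å sieves, rt to 40 °C
Reagents that add atoms: none
Why: Aminocatalysed tandem oxa-Michael/Henry condensation, in which an ortho phenol adds reversibly to the nitroalkene, the resulting nitronate (the masked acyl anion of the future C3 carbonyl) attacks the iminium-activated formyl carbon C4 so that two carbonyl-type carbons are joined and ring C closes, loss of water gives the push-pull nitrochromene, and C2 is fixed as S because only the oxa-Michael adduct that fits the open face of the chiral iminium ion goes on irreversibly.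

Step 4
Reactants: 8 (2S)-5-hydroxy-3-nitro-2-[3,4,5-tris(benzyloxy)phenyl]-2H-chromen-7-yl 3,4,5-tris(benzyloxy)benzoate
Product: 10 (2S)-5-hydroxy-3-oxo-2-[3,4,5-tris(benzyloxy)phenyl]-3,4-dihydro-2H-chromen-7-yl 3,4,5-tris(benzyloxy)benzoate, via sodium nitronate 9 (not isolated)
Conditions: NaBH4, THF/EtOH, −20 to 0 °C; then aq. TiCl3 (5 equiv), NH4OAc buffer (pH 5–6), THF, 0 °C to rt
Reagents that add atoms: water O
Why: Conjugate hydride reduction followed by a McMurry-type TiCl3 Nef reaction, in which hydride adds to C4 (creating the CH2), trivalent titanium reduces the nitronate through the oxime to the imine, and buffered hydrolysis unmasks the C3 ketone under cold, near-neutral conditions that spare the aryl ester, benzyl ethers and phenol and are short enough to keep C2 intact.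

Step 5
Reactants: 10 (2S)-5-hydroxy-3-oxo-2-[3,4,5-tris(benzyloxy)phenyl]-3,4-dihydro-2H-chromen-7-yl 3,4,5-tris(benzyloxy)benzoate
Product: 11 (2S,3R)-3,5-dihydroxy-2-[3,4,5-tris(benzyloxy)phenyl]-3,4-dihydro-2H-chromen-7-yl 3,4,5-tris(benzyloxy)benzoate
Conditions: (S)-2-methyl-CBS-oxazaborolidine (1.0 equiv), BH3·SMe2 (2.5 equiv), THF/toluene, −40 °C; MeOH quench
Reagents that add atoms: none
Why: Corey–Bakshi–Shibata reduction, in which the (S)-oxazaborolidine binds the ketone with the bulkier C2 side turned away and delivers hydride from coordinated borane to the face that gives the 3R carbinol (the 2,3-trans alcohol), so reagent control is set against the intrinsic preference of flavan-3-ones for attack anti to the 2-aryl group (which gives cis), while the non-basic cold medium keeps C2 from epimerising and leaves the aryl ester alone.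

Step 6
Reactants: 11 (2S,3R)-3,5-dihydroxy-2-[3,4,5-tris(benzyloxy)phenyl]-3,4-dihydro-2H-chromen-7-yl 3,4,5-tris(benzyloxy)benzoate
Product: 12 (2S,3R)-3,5-dihydroxy-2-(3,4,5-trihydroxyphenyl)-3,4-dihydro-2H-chromen-7-yl 3,4,5-trihydroxybenzoate
Conditions: H2 (1 atm), 20% Pd(OH)2/C, THF/MeOH 1:1, rt
Reagents that add atoms: none
Why: Catalytic hydrogenolysis, in which all six O-benzyl groups leave as toluene under neutral conditions that touch neither the aryl ester, the ring C ether nor the two stereocentres.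

**Compound list**
1 | 3,4,5-tris(benzyloxy)benzaldehyde | O=Cc1cc(OCc2ccccc2)c(OCc2ccccc2)c(OCc2ccccc2)c1 | starting material
2 | nitromethane | C[N+](=O)[O-] | starting material
3 | (E)-1,2,3-tris(benzyloxy)-5-(2-nitroethenyl)benzene | O=[N+]([O-])/C=C/c1cc(OCc2ccccc2)c(OCc2ccccc2)c(OCc2ccccc2)c1 | intermediate
4 | 2,4,6-trihydroxybenzaldehyde | O=Cc1c(O)cc(O)cc1O | starting material
5 | 3,4,5-tris(benzyloxy)benzoyl chloride | O=C(Cl)c1cc(OCc2ccccc2)c(OCc2ccccc2)c(OCc2ccccc2)c1 | starting material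
6 | 4-formyl-3,5-dihydroxyphenyl 3,4,5-tris(benzyloxy)benzoate | O=Cc1c(O)cc(OC(=O)c2cc(OCc3ccccc3)c(OCc3ccccc3)c(OCc3ccccc3)c2)cc1O | intermediate
7 | (2S)-4,5-dihydroxy-3-nitro-2-[3,4,5-tris(benzyloxy)phenyl]chroman-7-yl 3,4,5-tris(benzyloxy)benzoate (nitro-aldol adduct; C3 and C4 undefined, both lost on dehydration) | O=C(Oc1cc(O)c2c(c1)O[C@@H](c3cc(OCc4ccccc4)c(OCc4ccccc4)c(OCc4ccccc4)c3)C([N+](=O)[O-])C2O)c5cc(OCc6ccccc6)c(OCc6ccccc6)c(OCc6ccccc6)c5 | intermediate
8 | (2S)-5-hydroxy-3-nitro-2-[3,4,5-tris(benzyloxy)phenyl]-2H-chromen-7-yl 3,4,5-tris(benzyloxy)benzoate | O=C(Oc1cc(O)c2c(c1)O[C@@H](c3cc(OCc4ccccc4)c(OCc4ccccc4)c(OCc4ccccc4)c3)C([N+](=O)[O-])=C2)c5cc(OCc6ccccc6)c(OCc6ccccc6)c(OCc6ccccc6)c5 | intermediate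
9 | sodium aci-nitronate of the (2S)-3-nitrochroman derived from 8 | O=C(Oc1cc(O)c2c(c1)O[C@@H](c3cc(OCc4ccccc4)c(OCc4ccccc4)c(OCc4ccccc4)c3)C(=[N+]([O-])[O-])C2)c5cc(OCc6ccccc6)c(OCc6ccccc6)c(OCc6ccccc6)c5.[Na+] | intermediate
10 | (2S)-5-hydroxy-3-oxo-2-[3,4,5-tris(benzyloxy)phenyl]-3,4-dihydro-2H-chromen-7-yl 3,4,5-tris(benzyloxy)benzoate | O=C(Oc1cc(O)c2c(c1)O[C@@H](c3cc(OCc4ccccc4)c(OCc4ccccc4)c(OCc4ccccc4)c3)C(=O)C2)c5cc(OCc6ccccc6)c(OCc6ccccc6)c(OCc6ccccc6)c5 | intermediate
11 | (2S,3R)-3,5-dihydroxy-2-[3,4,5-tris(benzyloxy)phenyl]-3,4-dihydro-2H-chromen-7-yl 3,4,5-tris(benzyloxy)benzoate | O=C(Oc1cc(O)c2c(c1)O[C@@H](c3cc(OCc4ccccc4)c(OCc4ccccc4)c(OCc4ccccc4)c3)[C@H](O)C2)c5cc(OCc6ccccc6)c(OCc6ccccc6)c(OCc6ccccc6)c5 | intermediate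
12 | (2S,3R)-3,5-dihydroxy-2-(3,4,5-trihydroxyphenyl)-3,4-dihydro-2H-chromen-7-yl 3,4,5-trihydroxybenzoate | O=C(Oc1cc(O)c2c(c1)O[C@@H](c1cc(O)c(O)c(O)c1)[C@H](O)C2)c1cc(O)c(O)c(O)c1 | target

**Step count**
Total steps: 6.
Longest linear sequence: 5 (1 → 3 → 8 → 10 → 11 → 12, or equally 4 → 6 → 8 → 10 → 11 → 12).

**Steps most likely to fail**

Step 3 (reactivity and ee with a hindered, strongly hydrogen-bonded, ester-bearing aldehyde). The fallback gives up asymmetric catalysis. Setting out again from 6 and 3, the same cascade is run with DABCO in MeCN at 40–60 °C. This gives the racemic 5-hydroxy-3-nitro-2-aryl-2H-chromen-7-yl gallate F1. Its enantiomers are separated by preparative SFC on an amylose-type chiral phase. The 2S enantiomer is 8, where the route is rejoined.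

Step 4 (racemisation of nitronate 9 by retro-oxa-Michael ring opening, or a Nef reaction that stalls at the oxime). The fallback avoids the ketone and brings the C3 oxygen in from the less hindered face.
- It sets out from 8. PhSH with catalytic Et3N adds to C4 to give the 2,4-trans β-nitro sulfide F2.
- Bu3SnH/AIBN in hot toluene removes the nitro and phenylthio groups by radical elimination to give the (2R)-flav-3-ene F3. The spatial arrangement at C2 is unchanged; only the descriptor changes.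
- OsO4 (cat.)/NMO dihydroxylates anti to the 2-aryl group to give the 2,3-trans-3,4-cis diol F4.
- Hydrogenolysis under the conditions of step 6 removes the doubly activated benzylic 4-OH together with the six benzyl groups. The route is rejoined at 12.

Step 5 (reagent control may not overcome the cis bias of the ketone). The fallback uses the substrate bias and then inverts C3.
- It sets out from 10. LiBH(s-Bu)3 in THF at −78 °C attacks anti to the 2-aryl group to give the (2S,3S)-cis alcohol F5.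
- Mitsunobu reaction with formic acid (PPh3, DIAD, THF, 0 °C) inverts C3 to give the (2S,3R)-3-O-formate F6.
- Brief methanolysis with NaHCO3 in MeOH at 0 °C cleaves the far more reactive formate in the presence of the aryl gallate. The route is rejoined at 11.

**Further compounds**
F1 | step 3 | racemic 5-hydroxy-3-nitro-2-[3,4,5-tris(benzyloxy)phenyl]-2H-chromen-7-yl 3,4,5-tris(benzyloxy)benzoate | O=C(Oc1cc(O)c2c(c1)OC(c3cc(OCc4ccccc4)c(OCc4ccccc4)c(OCc4ccccc4)c3)C([N+](=O)[O-])=C2)c5cc(OCc6ccccc6)c(OCc6ccccc6)c(OCc6ccccc6)c5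
F2 | step 4 | (2S,4R)-5-hydroxy-3-nitro-4-(phenylsulfanyl)-2-[3,4,5-tris(benzyloxy)phenyl]chroman-7-yl 3,4,5-tris(benzyloxy)benzoate (2,4-trans, mixture at C3) | O=C(Oc1cc(O)c2c(c1)O[C@@H](c3cc(OCc4ccccc4)c(OCc4ccccc4)c(OCc4ccccc4)c3)C([N+](=O)[O-])[C@@H]2Sc7ccccc7)c5cc(OCc6ccccc6)c(OCc6ccccc6)c(OCc6ccccc6)c5
F3 | step 4 | (2R)-5-hydroxy-2-[3,4,5-tris(benzyloxy)phenyl]-2H-chromen-7-yl 3,4,5-tris(benzyloxy)benzoate | O=C(Oc1cc(O)c2c(c1)O[C@@H](c3cc(OCc4ccccc4)c(OCc4ccccc4)c(OCc4ccccc4)c3)C=C2)c5cc(OCc6ccccc6)c(OCc6ccccc6)c(OCc6ccccc6)c5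
F4 | step 4 | (2S,3R,4R)-3,4,5-trihydroxy-2-[3,4,5-tris(benzyloxy)phenyl]chroman-7-yl 3,4,5-tris(benzyloxy)benzoate | O=C(Oc1cc(O)c2c(c1)O[C@@H](c3cc(OCc4ccccc4)c(OCc4ccccc4)c(OCc4ccccc4)c3)[C@H](O)[C@@H]2O)c5cc(OCc6ccccc6)c(OCc6ccccc6)c(OCc6ccccc6)c5
F5 | step 5 | (2S,3S)-3,5-dihydroxy-2-[3,4,5-tris(benzyloxy)phenyl]chroman-7-yl 3,4,5-tris(benzyloxy)benzoate | O=C(Oc1cc(O)c2c(c1)O[C@@H](c3cc(OCc4ccccc4)c(OCc4ccccc4)c(OCc4ccccc4)c3)[C@@H](O)C2)c5cc(OCc6ccccc6)c(OCc6ccccc6)c(OCc6ccccc6)c5
F6 | step 5 | (2S,3R)-3-(formyloxy)-5-hydroxy-2-[3,4,5-tris(benzyloxy)phenyl]chroman-7-yl 3,4,5-tris(benzyloxy)benzoate | O=C(Oc1cc(O)c2c(c1)O[C@@H](c3cc(OCc4ccccc4)c(OCc4ccccc4)c(OCc4ccccc4)c3)[C@H](OC=O)C2)c5cc(OCc6ccccc6)c(OCc6ccccc6)c(OCc6ccccc6)c5
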